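The target is the meso, all-cis oxolane: the syringyl groups on C2 and C5 and the hydroxymethyl arms on C3 and C4 share one ring face. The key step exploits two features. The aryl-flanked C2–O1–C5 segment is a masked 1,3-diaryl carbonyl ylide, and the cis C3–C4 edge is a masked maleic anhydride. One Rh2(OAc)4-catalysed operation unites a silyl-protected syringyl diazomethane, the matching aldehyde and the anhydride. It makes O1–C2, C2–C3 and C4–C5, the oxolane ring and all four stereocentres. Both aryl partners come from syringaldehyde. The diazo compound is prepared salt-free in a separate flask and dosed slowly. Reduction and desilylation finish the synthesis.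

Key step: step 4

Assumption: the four stereodescriptors of the target SMILES decode to the achiral meso isomer (2R,3R,4S,5S; all four ring substituents cis), so only relative configuration has to be controlled.
Abbreviation: Ar = 3,5-dimethoxy-4-(triisopropylsilyloxy)phenyl.

Step 1
Reactants: 1 syringaldehyde
Product: 2 3,5-dimethoxy-4-(triisopropylsilyloxy)benzaldehyde
Conditions: TIPSCl (1.3 equiv), imidazole (2.5 equiv), DMF, rt to 40 °C
Reagents that add atoms: triisopropylsilyl chloride, CC(C)[Si](Cl)(C(C)C)C(C)C
Why: Imidazole-promoted O-silylation of a phenol; the bulky triisopropylsilyl group is chosen because an aryl silyl ether para to a formyl group is prone to nucleophilic cleavage, and this one should withstand hydrazine and hydride yet still leave readily with fluoride.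

Step 2
Reactants: 2 3,5-dimethoxy-4-(triisopropylsilyloxy)benzaldehyde
Product: 3 (E)-hydrazone of 2 (ArCH=N–NH2)
Conditions: N2H4·H2O (10 equiv), EtOH, 0 °C to rt, 2 added to the hydrazine; aqueous wash, used the same day
Reagents that add atoms: hydrazine hydrate, NN.O
Why: Hydrazone condensation of an aromatic aldehyde, in which the large excess of hydrazine and the inverse addition suppress azine formation and the E geometry follows from steric preference.

Step 3
Reactants: 3 (E)-hydrazone of 2
Product: 4 [3,5-dimethoxy-4-(triisopropylsilyloxy)phenyl]diazomethane (cold CH2Cl2 solution, never concentrated)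
Conditions: activated MnO2 (8 equiv), Na2SO4, CH2Cl2, −10 to 0 °C, dark; cold filtration through Celite under Ar, stored briefly at −40 °C over 4 Å MS
Reagents that add atoms: none
Why: Dehydrogenation of an N-unsubstituted hydrazone with MnO2 is a known entry to aryldiazomethanes and gives a base-free, salt-free and sulfide-free solution, which matters because hydrazone anions, sulfinate or sulfides would attack maleic anhydride or divert the carbenoid in step 4.

Step 4
Reactants: 2 3,5-dimethoxy-4-(triisopropylsilyloxy)benzaldehyde; 4 [3,5-dimethoxy-4-(triisopropylsilyloxy)phenyl]diazomethane; 5 maleic anhydride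
Product: 8 meso all-cis 2,5-bis[3,5-dimethoxy-4-(triisopropylsilyloxy)phenyl]oxolane-3,4-dicarboxylic anhydride, via Rh2(OAc)4(=CHAr) carbenoid 6 (not isolated), via W-shaped carbonyl ylide 7 (not isolated)
Conditions: Rh2(OAc)4 (2 mol %), 2 (1.5 equiv), 5 (3 equiv), 4 Å MS, CH2Cl2, 0 °C; 4 (1 equiv, cold solution) by syringe pump over 6 h; excess 5 removed under high vacuum, 8 crystallised or passed quickly through dry silica
Reagents that add atoms: none
Why: Rh2(OAc)4 expels N2 from 4 to give the electrophilic carbenoid 6, the lone pair of the electron-rich aldehyde 2 attacks its carbene carbon (O1–C2 bond), and release of the catalyst leaves the 1,3-diaryl carbonyl ylide 7. The closest known reaction type is the rhodium-carbenoid three-component carbonyl ylide (3+2) cycloaddition of a diazo compound, an aldehyde and an electron-poor alkene, applied here without change of substrate class. The oxolane ring closes by an intermolecular suprafacial 4π+2π cycloaddition in which C2–C3 and C4–C5 form in one event, driven by the match between the high HOMO of the donor-substituted ylide and the low LUMO of 5. C2 and C5 become cis because 7 reacts from its least crowded extended geometry with each aryl group anti to the far ylide carbon; C3 and C4 stay cis because the alkene is locked Z in its ring, so even asynchronous bonding cannot scramble them; and the C2/C3 and C4/C5 pairs become cis through the endo transition state, where the two anhydride carbonyls lie under the C–O–C unit and gain secondary orbital and electrostatic stabilisation. The step needs endo over exo selectivity, secured by those two carbonyl groups and the low temperature, and chemoselectivity, secured because the strongly nucleophilic diazo carbon of 4 should meet the catalyst far faster than it adds to 5 when slow dosing keeps it at trace concentration, while the excess of very electron-poor 5 captures 7 before it can close to the oxirane or add to a second molecule of 2. In 8 the cis ring fusion protects C3 and C4, since inversion of either centre would require a strained trans-fused bicyclo[3.3.0] system.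

Step 5
Reactants: 8 meso all-cis 2,5-diaryloxolane-3,4-dicarboxylic anhydride
Product: 9 meso all-cis [2,5-bis(Ar)oxolane-3,4-diyl]dimethanol (bis-triisopropylsilyl ether of the target)
Conditions: LiAlH4 (3 equiv), THF, 0 °C to rt; Na2SO4·10H2O quench, filtration
Reagents that add atoms: none
Why: Exhaustive hydride reduction of a cyclic anhydride to the 1,4-diol, routine for maleic anhydride cycloadducts, touches no stereocentre because hydride addition to each carbonyl is much faster than enolisation, and the aryl silyl ethers and the oxolane are inert under these conditions.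

Step 6
Reactants: 9 meso all-cis [2,5-bis(Ar)oxolane-3,4-diyl]dimethanol
Product: 10 [(2R,3R,4S,5S)-2,5-bis(4-hydroxy-3,5-dimethoxyphenyl)oxolane-3,4-diyl]dimethanol (meso, all-cis; target)
Conditions: TBAF (2.5 equiv), AcOH (3 equiv), THF, 0 °C; pH 7 phosphate buffer work-up, acid-free purification
Reagents that add atoms: none
Why: Fluoride-induced cleavage of aryl silyl ethers is driven by the strong Si–F bond, and the acetic acid buffer keeps the liberated phenols protonated, so that neither phenoxide-triggered quinone methide ring opening (which would scramble C2 and C5) nor acid-induced benzylic ionisation can start.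

Compound list
1 | syringaldehyde (4-hydroxy-3,5-dimethoxybenzaldehyde) | COc1cc(C=O)cc(OC)c1O | starting material
2 | 3,5-dimethoxy-4-(triisopropylsilyloxy)benzaldehyde | COc1cc(C=O)cc(OC)c1O[Si](C(C)C)(C(C)C)C(C)C | intermediate
3 | (E)-[3,5-dimethoxy-4-(triisopropylsilyloxy)benzylidene]hydrazine | COc1cc(/C=N/N)cc(OC)c1O[Si](C(C)C)(C(C)C)C(C)C | intermediate
4 | [3,5-dimethoxy-4-(triisopropylsilyloxy)phenyl]diazomethane | COc1cc(C=[N+]=[N-])cc(OC)c1O[Si](C(C)C)(C(C)C)C(C)C | intermediate
5 | maleic anhydride | O=C1OC(=O)C=C1 | starting material
6 | carbenoid Rh2(OAc)4(=CHAr), not isolated | COc1cc(C=[Rh+2][Rh+2])cc(OC)c1O[Si](C(C)C)(C(C)C)C(C)C.CC(=O)[O-].CC(=O)[O-].CC(=O)[O-].CC(=O)[O-] | intermediate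
7 | 1,3-bis(Ar) carbonyl ylide, extended W geometry, not isolated | COc1cc(/C=[O+]/[CH-]c2cc(OC)c(O[Si](C(C)C)(C(C)C)C(C)C)c(OC)c2)cc(OC)c1O[Si](C(C)C)(C(C)C)C(C)C | intermediate
8 | meso all-cis 2,5-bis(Ar)oxolane-3,4-dicarboxylic anhydride (cis-fused; both aryl groups on the face of the anhydride ring) | COc1cc([C@H]2O[C@@H](c3cc(OC)c(O[Si](C(C)C)(C(C)C)C(C)C)c(OC)c3)[C@@H](C(=O)O4)[C@H]2C4=O)cc(OC)c1O[Si](C(C)C)(C(C)C)C(C)C | intermediate
9 | meso all-cis [2,5-bis(Ar)oxolane-3,4-diyl]dimethanol | COc1cc([C@H]2O[C@@H](c3cc(OC)c(O[Si](C(C)C)(C(C)C)C(C)C)c(OC)c3)[C@@H](CO)[C@H]2CO)cc(OC)c1O[Si](C(C)C)(C(C)C)C(C)C | intermediate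
10 | [(2R,3R,4S,5S)-2,5-bis(4-hydroxy-3,5-dimethoxyphenyl)oxolane-3,4-diyl]dimethanol (meso, all-cis) | COc1cc([C@H]2O[C@@H](c3cc(OC)c(O)c(OC)c3)[C@@H](CO)[C@H]2CO)cc(OC)c1O | target

Total step count: 6.
Longest linear sequence: 6 steps (1 → 2 → 3 → 4 → 8 → 9 → 10). Compound 2 enters a second time in step 4.

Steps most likely to fail

Step 4.
- **Risk:** Steric repulsion between the two aryl groups and the anhydride may let the exo approach compete with the endo one. Material may also be lost through uncatalysed addition of the diazo compound to the alkene, or through collapse of the ylide before it is trapped.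
- **Fallback:** It sets out from 2 and 4 and takes the setting of C3 and C4 out of the cycloaddition. The same Rh2(OAc)4 three-component reaction is run with dimethyl acetylenedicarboxylate in place of 5. Only the extended ylide geometry then matters, and the product should be dimethyl cis-2,5-bis(Ar)-2,5-dihydrofuran-3,4-dicarboxylate F1. Syn hydrogenation (H2, Rh/Al2O3, EtOAc; a catalyst with a low tendency to cleave benzylic C–O bonds) should occur on the face that carries only H2 and H5. This pushes both esters onto the aryl face and gives dimethyl all-cis-2,5-bis(Ar)oxolane-3,4-dicarboxylate F2. LiAlH4 reduction of F2 comes back to the route at 9.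

Step 3.
- **Risk:** The electron-rich diazoalkane may decompose on the oxidant surface or in storage through azine formation, carbene dimerisation or protonation by traces of acid. Incomplete oxidation may leave hydrazone, which would poison the catalyst and acylate on the anhydride.
- **Fallback:** It sets out from 2, keeps no stock of diazo compound and never lets it meet the anhydride. Condensation with 4-methylbenzenesulfonohydrazide gives the tosylhydrazone of 2 F3, and NaH in THF gives its sodium salt F4. F4 is warmed to 40 °C with 2, Rh2(OAc)4, catalytic tetrahydrothiophene and BnEt3NCl in MeCN (Bamford–Stevens release coupled to catalytic sulfur ylide epoxidation). This liberates 4 slowly and passes its carbene through 6 to the tetrahydrothiophenium benzylide F5, which converts 2 into racemic trans-2,3-bis(Ar)oxirane F6. F6 is then irradiated with blue light in the presence of 9-mesityl-10-methylacridinium tetrafluoroborate and 5. Electron-transfer-induced C–C cleavage of the oxirane regenerates ylide 7, and the cycloaddition comes back to the route at 8.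

Step 5.
- **Risk:** The basic hydride may cause enolisation after the first ring opening. This could lead to epimerisation at C3 or C4 or to β-elimination of O1. Reduction may also stall at the lactone stage in the crowded all-cis array, and the anhydride may hydrolyse during handling.
- **Fallback:** It sets out from 8 and changes from a nucleophilic to an electrophilic reductant. Deliberate hydrolysis (H2O, THF, rt) gives all-cis 2,5-bis(Ar)oxolane-3,4-dicarboxylic acid F7. BH3·THF (0 °C to rt) reduces carboxylic acids under non-basic conditions and converts F7 into the diol, coming back to the route at 9.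

Further compounds
F1 | step 4 | dimethyl cis-2,5-bis(Ar)-2,5-dihydrofuran-3,4-dicarboxylate (meso) | COc1cc([C@H]2O[C@@H](c3cc(OC)c(O[Si](C(C)C)(C(C)C)C(C)C)c(OC)c3)C(C(=O)OC)=C2C(=O)OC)cc(OC)c1O[Si](C(C)C)(C(C)C)C(C)C
F2 | step 4 | dimethyl all-cis-2,5-bis(Ar)oxolane-3,4-dicarboxylate (meso) | COc1cc([C@H]2O[C@@H](c3cc(OC)c(O[Si](C(C)C)(C(C)C)C(C)C)c(OC)c3)[C@@H](C(=O)OC)[C@H]2C(=O)OC)cc(OC)c1O[Si](C(C)C)(C(C)C)C(C)C
F3 | step 3 | (E)-N'-[3,5-dimethoxy-4-(triisopropylsilyloxy)benzylidene]-4-methylbenzenesulfonohydrazide | COc1cc(/C=N/NS(=O)(=O)c2ccc(C)cc2)cc(OC)c1O[Si](C(C)C)(C(C)C)C(C)C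
F4 | step 3 | sodium salt of F3 | COc1cc(/C=N/[N-]S(=O)(=O)c2ccc(C)cc2)cc(OC)c1O[Si](C(C)C)(C(C)C)C(C)C.[Na+]
F5 | step 3 | tetrahydrothiophenium (Ar)methylide | COc1cc([CH-][S+]2CCCC2)cc(OC)c1O[Si](C(C)C)(C(C)C)C(C)C
F6 | step 3 | trans-2,3-bis(Ar)oxirane (racemic, one enantiomer drawn) | COc1cc([C@H]2O[C@@H]2c3cc(OC)c(O[Si](C(C)C)(C(C)C)C(C)C)c(OC)c3)cc(OC)c1O[Si](C(C)C)(C(C)C)C(C)C
F7 | step 5 | all-cis 2,5-bis(Ar)oxolane-3,4-dicarboxylic acid (meso) | COc1cc([C@H]2O[C@@H](c3cc(OC)c(O[Si](C(C)C)(C(C)C)C(C)C)c(OC)c3)[C@@H](C(=O)O)[C@H]2C(=O)O)cc(OC)c1O[Si](C(C)C)(C(C)C)C(C)C
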